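**Plan**
1. Retrosynthesis: first cut C4–C3' (ring C to the chalcone ring, ring A'), giving a flavan-4-yl cation and 2',6'-dihydroxy-4'-methoxychalcone; then cut O1–C2 of ring C, giving an ortho-cinnamylphenol; then cut C4–C4a, giving 2,5-dimethoxybenzene-1,3-diol and cinnamyl alcohol.
2. Forward: the ring A diol is made from a dibromide and C-cinnamylated; ring C is closed at O1–C2; C4–H is oxidised and ring A acetylated; the chalcone (one separate step) is joined at C4; the acetate is removed.
3. Enabling feature: C2 carries the unsubstituted phenyl ring B and stands 1,5 to the oxygen on C8a, so a C2=C3 styrene is a latent benzylic C2 cation that this oxygen can capture. Ring A and ring A' both come from symmetric phenols with equivalent ring positions, so no regiochemical choice arises.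
4. Stereochemistry: C2 (R) comes from a chiral Brønsted acid in the ring closure; C4 (R) follows by 1,3-induction, the chalcone ring adding to the C4 cation anti to the 2-phenyl (2,4-trans).
5. Helper: a 7-O-acetyl group damps the nucleophilicity of ring A during the union and is removed in the last step.

Key step: step 4

Remark: the SMILES is read as the (2R,4R) isomer, with the 2-phenyl and the 4-aryl group trans on ring C; 2,6-dibromo-4-methoxyphenol is taken as an article of commerce.

**Route**

Step 1
Reactants: 1 2,6-dibromo-4-methoxyphenol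
Product: 2 1,3-dibromo-2,5-dimethoxybenzene
Conditions: MeI, K2CO3, DMF, 25 °C
Reagents that add atoms: iodomethane, CI
Why: Williamson O-methylation, in which the phenoxide (made more acidic by the two ortho bromines) displaces iodide from the unhindered methyl carbon.

Step 2
Reactants: 2 1,3-dibromo-2,5-dimethoxybenzene
Product: 4 2,5-dimethoxybenzene-1,3-diol, via 3-bromo-2,5-dimethoxyphenol 3 (not isolated)
Conditions: Pd2(dba)3 (2 mol %), tBuXPhos (8 mol %), KOH, 1,4-dioxane/H2O, 100 °C, argon; then aq. HCl
Reagents that add atoms: potassium hydroxide, [K+].[OH-]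
Why: Twofold palladium-catalysed hydroxylation of an aryl bromide (C–O cross-coupling with hydroxide), in which the bulky biarylphosphine should drive C–O reductive elimination even from the electron-rich bromophenoxide 3.

Step 3
Reactants: 4 2,5-dimethoxybenzene-1,3-diol; 5 (E)-cinnamyl alcohol
Product: 6 4-[(2E)-3-phenylprop-2-en-1-yl]-2,5-dimethoxybenzene-1,3-diol
Conditions: TsOH·H2O (5 mol %), MeCN, 25 °C; 4 in threefold excess, 5 added slowly
Reagents that add atoms: none
Why: Dehydrative Friedel–Crafts allylation, in which the acid ionizes 5 to the cinnamyl cation and the symmetric diol captures its unsubstituted terminus through C4 (identical with C6, the only free ring carbon, ortho/para to both hydroxyls) to give the linear E-styrene, the excess of 4 limiting double alkylation.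

Step 4
Reactants: 6 4-[(2E)-3-phenylprop-2-en-1-yl]-2,5-dimethoxybenzene-1,3-diol
Product: 7 (2R)-5,8-dimethoxy-2-phenyl-3,4-dihydro-2H-chromen-7-ol
Conditions: chiral BINOL-derived N-triflyl imidodiphosphorimidate (IDPi) Brønsted acid (5 mol %, antipode chosen to give 2R), CHCl3, 5 Å molecular sieves, 40 °C
Reagents that add atoms: none
Why: Proposed new method: the confined chiral acid should protonate C3 of the C2=C3 styrene while its anion, hydrogen-bonded to the hydroxyl ortho to the side chain (the later O1), delivers that oxygen to the developing benzylic cation at C2, so that the O1–C2 bond forms in an asynchronous Markovnikov hydroalkoxylation. The closest known reaction types are the enantioselective intramolecular hydroalkoxylation of alkenols under imidodiphosphorimidate catalysis and the racemic strong-acid cyclization of 2-cinnamylphenols to flavans; new is enantiocontrol with a phenol nucleophile on a 1,2-disubstituted styrene. Ring C closes in the 6-endo-trig mode. The one new stereocentre, C2, is set by the catalyst alone, whose chiral pocket distinguishes the two faces of the planar C2 carbon (R with the antipode chosen). Six- rather than five-membered closure is needed and is secured by the phenyl on C2, the only carbon that can carry benzylic charge, and site selectivity between the two hydroxyls is secured because only the one ortho to the side chain can reach C2. The uncatalysed racemic pathway must stay slow, which the weakly polar medium and the moderate temperature are meant to ensure.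

Step 5
Reactants: 7 (2R)-5,8-dimethoxy-2-phenyl-3,4-dihydro-2H-chromen-7-ol
Product: 9 (2R)-4,5,8-trimethoxy-2-phenyl-3,4-dihydro-2H-chromen-7-ol (mixture of C4 epimers), via quinone methide 8 (not isolated)
Conditions: DDQ (1.0 equiv), CH2Cl2/MeOH 5:1, −20 to 0 °C
Reagents that add atoms: methanol, CO
Why: DDQ oxidation of a para-alkylphenol, in which hydride abstraction from C4 (para to the C7 hydroxyl through C4a and flanked by the O1 and 5-OMe donors) gives quinone methide 8 and 1,6-addition of methanol restores ring A, C2 not being touched and the C4 configuration being of no consequence.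

Step 6
Reactants: 9 (2R)-4,5,8-trimethoxy-2-phenyl-3,4-dihydro-2H-chromen-7-ol
Product: 10 (2R)-4,5,8-trimethoxy-2-phenyl-3,4-dihydro-2H-chromen-7-yl acetate (mixture of C4 epimers)
Conditions: Ac2O, pyridine, DMAP (cat.), CH2Cl2, 0 °C
Reagents that add atoms: acetic anhydride, CC(=O)OC(C)=O
Why: Nucleophile-catalysed O-acylation of the only free hydroxyl, which turns the strongly donating C7 oxygen into an acetate so that C6 of ring A no longer competes as a Friedel–Crafts nucleophile in step 8.

Step 7
Reactants: 11 1-(2,6-dihydroxy-4-methoxyphenyl)ethanone; 12 benzaldehyde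
Product: 14 (2E)-1-(2,6-dihydroxy-4-methoxyphenyl)-3-phenylprop-2-en-1-one, via aldol adduct 13 (not isolated)
Conditions: KOH (50 % aq.), EtOH, 0 to 25 °C; then cold 1 M HCl to pH 5
Reagents that add atoms: none
Why: Claisen–Schmidt condensation, in which the methyl ketone enolate adds to benzaldehyde and E1cB dehydration of aldol 13 gives the conjugated E-enone, the open-chain chalcone phenoxide being favoured over the flavanone in strong alkali.

Step 8
Reactants: 10 (2R)-4,5,8-trimethoxy-2-phenyl-3,4-dihydro-2H-chromen-7-yl acetate; 14 (2E)-1-(2,6-dihydroxy-4-methoxyphenyl)-3-phenylprop-2-en-1-one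
Product: 15 (2R,4R)-4-{2,4-dihydroxy-6-methoxy-3-[(2E)-3-phenylprop-2-enoyl]phenyl}-5,8-dimethoxy-2-phenyl-3,4-dihydro-2H-chromen-7-yl acetate
Conditions: Sc(OTf)3 (10 mol %), MeCN/CH2Cl2, 0 to 25 °C; 14 (3 equiv), 10 added slowly
Reagents that add atoms: none
Why: Friedel–Crafts alkylation, in which Lewis-acid ionization of the benzylic methyl ether gives the flavan-4-yl cation and the equivalent C3'/C5' positions of 14 should attack axially on the face anti to the pseudo-equatorial 2-phenyl of the sofa-shaped cation, setting C4 as R (2,4-trans) with the new aryl group pseudo-axial and clear of the peri 5-OMe.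

Step 9
Reactants: 15 (2R,4R)-4-{2,4-dihydroxy-6-methoxy-3-[(2E)-3-phenylprop-2-enoyl]phenyl}-5,8-dimethoxy-2-phenyl-3,4-dihydro-2H-chromen-7-yl acetate
Product: 16 (2E)-1-{3-[(2R,4R)-7-hydroxy-5,8-dimethoxy-2-phenyl-3,4-dihydro-2H-chromen-4-yl]-2,6-dihydroxy-4-methoxyphenyl}-3-phenylprop-2-en-1-one
Conditions: K2CO3 (cat.), MeOH, 0 °C; AcOH quench
Reagents that add atoms: none
Why: Base-catalysed transesterification (Zemplén-type methanolysis) of the aryl acetate, brief and cold enough that the enone, the chalcone hydroxyls and both stereocentres should be left alone.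

**Compound list**
1 | 2,6-dibromo-4-methoxyphenol | COc1cc(Br)c(O)c(Br)c1 | starting material
2 | 1,3-dibromo-2,5-dimethoxybenzene | COc1cc(Br)c(OC)c(Br)c1 | intermediate
3 | 3-bromo-2,5-dimethoxyphenol (not isolated) | COc1cc(O)c(OC)c(Br)c1 | intermediate
4 | 2,5-dimethoxybenzene-1,3-diol | COc1cc(O)c(OC)c(O)c1 | intermediate
5 | (E)-cinnamyl alcohol | OC/C=C/c1ccccc1 | starting material
6 | 4-[(2E)-3-phenylprop-2-en-1-yl]-2,5-dimethoxybenzene-1,3-diol | COc1cc(O)c(OC)c(O)c1C/C=C/c1ccccc1 | intermediate
7 | (2R)-5,8-dimethoxy-2-phenyl-3,4-dihydro-2H-chromen-7-ol | COc1cc(O)c(OC)c2c1CC[C@H](c1ccccc1)O2 | intermediate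
8 | (2R)-5,8-dimethoxy-2-phenyl-2,3-dihydro-7H-chromen-7-one, para-quinone methide with C4=C4a (not isolated) | COC1=CC(=O)C(OC)=C2O[C@@H](c3ccccc3)CC=C12 | intermediate
9 | (2R)-4,5,8-trimethoxy-2-phenyl-3,4-dihydro-2H-chromen-7-ol, C4 epimers | COC1C[C@H](c2ccccc2)Oc2c(OC)c(O)cc(OC)c21 | intermediate
10 | (2R)-4,5,8-trimethoxy-2-phenyl-3,4-dihydro-2H-chromen-7-yl acetate, C4 epimers | COC1C[C@H](c2ccccc2)Oc2c(OC)c(OC(C)=O)cc(OC)c21 | intermediate
11 | 1-(2,6-dihydroxy-4-methoxyphenyl)ethanone | CC(=O)c1c(O)cc(OC)cc1O | starting material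
12 | benzaldehyde | O=Cc1ccccc1 | starting material
13 | 3-hydroxy-1-(2,6-dihydroxy-4-methoxyphenyl)-3-phenylpropan-1-one, racemic aldol adduct (not isolated) | COc1cc(O)c(C(=O)CC(O)c2ccccc2)c(O)c1 | intermediate
14 | (2E)-1-(2,6-dihydroxy-4-methoxyphenyl)-3-phenylprop-2-en-1-one | COc1cc(O)c(C(=O)/C=C/c2ccccc2)c(O)c1 | intermediate
15 | (2R,4R)-4-{2,4-dihydroxy-6-methoxy-3-[(2E)-3-phenylprop-2-enoyl]phenyl}-5,8-dimethoxy-2-phenyl-3,4-dihydro-2H-chromen-7-yl acetate | COc1cc(O)c(C(=O)/C=C/c2ccccc2)c(O)c1[C@H]1C[C@H](c2ccccc2)Oc2c(OC)c(OC(C)=O)cc(OC)c21 | intermediate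
16 | (2E)-1-{3-[(2R,4R)-7-hydroxy-5,8-dimethoxy-2-phenyl-3,4-dihydro-2H-chromen-4-yl]-2,6-dihydroxy-4-methoxyphenyl}-3-phenylprop-2-en-1-one | COc1cc(O)c(C(=O)/C=C/c2ccccc2)c(O)c1[C@H]1C[C@H](c2ccccc2)Oc2c(OC)c(O)cc(OC)c21 | target

**Count and risks**
Total steps: 9. Longest linear sequence: 8 (steps 1–6, 8, 9); step 7 makes the chalcone fragment.

Step 4 (the new method). The risks are insufficient face discrimination at C2, a competing racemic background cyclization, and acid-induced loss or migration of the cinnamyl group by ipso-protonation of the very electron-rich ring A. The fallback uses known chemistry, sets out from 4 and returns at 7. Conjugate Friedel–Crafts alkylation of 4 with 1-phenylprop-2-en-1-one under catalytic TsOH should give 3-(2,4-dihydroxy-3,6-dimethoxyphenyl)-1-phenylpropan-1-one F1. Noyori transfer hydrogenation with RuCl[(S,S)-TsDPEN](p-cymene) and HCO2H/Et3N should give 4-[(3S)-3-hydroxy-3-phenylpropyl]-2,5-dimethoxybenzene-1,3-diol F2. Mitsunobu cyclization (PPh3, DIAD, THF, high dilution) then forms the same O1–C2 bond with inversion at the carbinol carbon and gives 7.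

Step 5. The risks are a second hydride abstraction from the product (towards the ketone or flavylium level) and oxidation of the electron-rich ring instead of the C4–H bond. The fallback brings the C4 oxygen in with the carbon skeleton instead of by C–H oxidation; it sets out from 4 (with 12) and returns at 15. C-Acetylation of 4 (Ac2O, BF3·OEt2) should give 1-(2,4-dihydroxy-3,6-dimethoxyphenyl)ethanone F3, and Claisen–Schmidt condensation with 12 gives (2E)-1-(2,4-dihydroxy-3,6-dimethoxyphenyl)-3-phenylprop-2-en-1-one F4. An enantioselective intramolecular oxa-Michael addition under a cinchona-alkaloid thiourea catalyst gives (2R)-7-hydroxy-5,8-dimethoxy-2-phenyl-2,3-dihydro-4H-chromen-4-one F5. NaBH4 reduction gives (2R)-5,8-dimethoxy-2-phenyl-3,4-dihydro-2H-chromene-4,7-diol F6, and diacetylation (Ac2O, pyridine) gives (2R)-5,8-dimethoxy-2-phenyl-3,4-dihydro-2H-chromene-4,7-diyl diacetate F7. F7 is ionized at C4 in place of 10 under the conditions of step 8 and gives 15.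

Step 8. The risks are sluggish ionization of the deactivated ether, double alkylation of the chalcone ring, acid-induced cyclization of the chalcone to a flavanone, and poor facial selectivity at C4. The fallback joins the ketone first and builds the enone last; it sets out from 10 and 11 and returns at 16. Friedel–Crafts union of 10 with acetophenone 11, which tolerates stronger acid (TfOH cat.), should give (2R,4R)-4-(3-acetyl-2,4-dihydroxy-6-methoxyphenyl)-5,8-dimethoxy-2-phenyl-3,4-dihydro-2H-chromen-7-yl acetate F8. Claisen–Schmidt condensation of F8 with 12 (KOH, EtOH) then forms the E-enone and cleaves the acetate in the same operation, giving 16.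

**Further compounds**
F1 | step 4 | 3-(2,4-dihydroxy-3,6-dimethoxyphenyl)-1-phenylpropan-1-one | COc1cc(O)c(OC)c(O)c1CCC(=O)c1ccccc1
F2 | step 4 | 4-[(3S)-3-hydroxy-3-phenylpropyl]-2,5-dimethoxybenzene-1,3-diol | COc1cc(O)c(OC)c(O)c1CC[C@H](O)c1ccccc1
F3 | step 5 | 1-(2,4-dihydroxy-3,6-dimethoxyphenyl)ethanone | CC(=O)c1c(OC)cc(O)c(OC)c1O
F4 | step 5 | (2E)-1-(2,4-dihydroxy-3,6-dimethoxyphenyl)-3-phenylprop-2-en-1-one | COc1cc(O)c(OC)c(O)c1C(=O)/C=C/c1ccccc1
F5 | step 5 | (2R)-7-hydroxy-5,8-dimethoxy-2-phenyl-2,3-dihydro-4H-chromen-4-one | COc1cc(O)c(OC)c2c1C(=O)C[C@H](c1ccccc1)O2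
F6 | step 5 | (2R)-5,8-dimethoxy-2-phenyl-3,4-dihydro-2H-chromene-4,7-diol, C4 epimers | COc1cc(O)c(OC)c2c1C(O)C[C@H](c1ccccc1)O2
F7 | step 5 | (2R)-5,8-dimethoxy-2-phenyl-3,4-dihydro-2H-chromene-4,7-diyl diacetate, C4 epimers | COc1cc(OC(C)=O)c(OC)c2c1C(OC(C)=O)C[C@H](c1ccccc1)O2
F8 | step 8 | (2R,4R)-4-(3-acetyl-2,4-dihydroxy-6-methoxyphenyl)-5,8-dimethoxy-2-phenyl-3,4-dihydro-2H-chromen-7-yl acetate | COc1cc(O)c(C(C)=O)c(O)c1[C@H]1C[C@H](c2ccccc2)Oc2c(OC)c(OC(C)=O)cc(OC)c21
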